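Working numbering used in the text: enone ring C1 (C=O), C2 (bears Cα of the propanoic acid), C3 (bears C1′), C4, C5, C6 (bears CH2OCHO); cyclohexyl ring C1′ (quaternary, methyl), C3′ (gem-dimethyl), C5′, C6′. Compound names use IUPAC locants, in which working C6 is C5 of the cyclohexenyl ring.

Remark: cyclohexane-1,2-dione is used as its stable enol tautomer 3, and the γ-keto acids 12, 13, 16 and 17 are drawn, like the target, in the open keto-acid form.

## The problem

- **Structure.** The target is a 2,3,6-trisubstituted cyclohex-2-enone. C2 carries an (R)-CH(CH3)CO2H group, C3 is bonded to the quaternary carbon C1′ of an (S)-1,3,3-trimethylcyclohexyl ring, and C6 (S) carries CH2OCHO.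
- **Hardest bond.** The C3–C1′ bond joins a tetrasubstituted alkene carbon to an all-carbon quaternary stereocentre. The three alkyl arms of C1′ (CH3, CH2–CMe2, CH2–CH2) differ only remotely, so catalyst-controlled face selection at C1′ is intrinsically weak.
- **No relay.** C1′, Cα and C6 are separated by sp2 atoms (1,4 and 1,5), and no unstrained ring can tie them together. A lactone between CO2H and the C6 oxymethyl group would hold a bridgehead alkene. Each centre must therefore be set on its own.
- **Labile groups.** Cα is allylic and α to a carboxyl, so it epimerises as an ester enolate. C6 is α to the ketone and β to an acyloxy group, so base epimerises it and expels formate (E1cB) to an exo-methylene ketone. The formate itself is hydrolytically fragile. C6 and the formate must therefore come last, under near-neutral conditions, and the acid should never need a base-labile protecting group.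
- **Enabling feature.** If C2 carries oxygen instead of carbon, the atoms O–C2=C3–C1′–C6′=C5′ are the product side of a [3,3] shift of an allyl vinyl ether whose C–O bond sits on C5′. The ring C1′–C6′ has the methyl pattern of isophorone (C1′-CH3 = isophorone C3-CH3, C3′ gem-dimethyl = C5, C5′ = carbonyl carbon). The fragment O=C1–C2(OH)=C3 is the enol of cyclohexane-1,2-dione. An oxygen stereocentre at C5′ can thus be traded for the quaternary centre C1′ while the hindered C3–C1′ bond is formed.

## Retrosynthesis

**17 ⇒ 16 (formyl C–O bond).** The formate is cut first, back to hydroxy acid 16. A neutral formyl donor acylates the primary alcohol and leaves CO2H alone, so no protecting group is needed. The forward step must avoid base.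

**16 ⇒ 15 ⇒ 13 (C6–CH2 bond).** The hydroxymethyl carbon is removed as formaldehyde, leaving the silyl dienol ether 15 of enone acid 13. Introducing this carbon earlier, on the dione, is not possible: a 1,2-dione enolises towards a substituted C6 and would scramble it. With C2 already carbon-substituted and the acid present as carboxylate, C6 is the only kinetic enolisation site. The forward reaction must select the enolate face by catalyst control.

**13 ⇒ 12 ⇒ 11 ⇒ 8 + 10 (Cα–H, then C2–Cα).** Cα is traced to the acrylic acid 12, so its configuration comes from a carboxylate-directed asymmetric hydrogenation. The C2–Cα bond is cut to enol triflate 8 and α-stannyl acrylate 10 (made from methyl propiolate 9). A flat sp2 acrylate unit is preferred to a secondary propionate nucleophile, which would have to couple at the most hindered position and would give no stereocontrol. The forward coupling must work on a triflate flanked by C=O and the tert-alkyl-bearing C3.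

**8 ⇒ 7 ⇒ 6 (C2–O handle, ring alkene).** The triflate comes from diosphenol 7, the hydrogenation product of cyclohexenyl diosphenol 6. The C2 oxygen is therefore the same oxygen that drives the key step.

**6 ⇒ 5 ⇒ 4 (C3–C1′ bond, key disconnection).** The C3–C1′ bond is cut by a retro-Claisen to the allyl vinyl ether 4, the isophoryl ether of the diosphenol. The precursor is two commercial six-membered rings joined through oxygen. The forward step forms the most hindered bond, sets C1′ by 1,3-transfer from the C–O centre, and leaves the C1 ketone and a C2 oxygen handle in place. It must run suprafacially and beat elimination.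

**4 ⇒ 2 + 3; 2 ⇒ 1.** The ether C–O bond is cut to (R)-isophorol 2 and diosphenol 3 (Mitsunobu, inversion, giving the (S)-ether). Alcohol 2 comes from isophorone 1 by catalytic enantioselective reduction. This is the only place where absolute configuration is bought for C1′.

## Roads not taken

**Alternative 1: conjugate addition of a latent enone (the obvious route).**
- Cut: C3–C1′ as aryl nucleophile plus β-methyl enone acceptor.
- Forward key step: Pd(II)/pyridine-oxazoline-catalysed conjugate addition of a meta-anisyl boron reagent to a 3-methylcyclohexenone acceptor to give ketone A1. Geminal dimethylation of the carbonyl then gives arene A2, and Birch reduction with hydrolysis gives enone A3.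
- Why the chosen plan is better: A3 has no handle at C2, and C2–H is the most hindered position of the molecule, next to the tert-alkyl group. Isophorone itself cannot serve as acceptor (β-methyl plus axial 5-methyl), so the gem-dimethyl group costs a separate step. About three more steps are needed to reach the stage of 8. The Claisen route delivers the quaternary centre, the C1 ketone and the C2 oxygen in one event from a C–O stereocentre.

**Alternative 2: aldol ring closure.**
- Cut: C2=C3, by intramolecular aldol condensation of 1,5-diketone A5, built from quaternary acid A4.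
- Forward key step: enolisation at the future C2 and attack on the tert-alkyl ketone, then dehydration.
- Why the chosen plan is better: A4 has no practical enantioselective access, since methylating a nearly Cs-symmetric ring enolate cannot tell CH2–CMe2 from CH2–CH2. The aldol addition to a neopentyl-type ketone to form a tetrasubstituted alkene is slow and reversible. The competing enolisations in A5 run through Cα and the future C6, so both labile centres would be set early only to be put at risk in the ring closure.

**Alternative 3: strain-release [4+2].**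
- Cut: C1–C2 and C3–C4, by Ni(0)-catalysed insertion of alkyne A6 into the unsubstituted C–C(O) bond of cyclobutanone A7.
- Forward key step: oxidative cyclisation, β-carbon elimination, reductive elimination.
- Why the chosen plan is better: A6 already contains a C(sp)–C1′ bond for which no stereocontrolled construction exists, and its propargylic Cα isomerises to an allenoate. The alkyne is shielded by a tert-alkyl group. The metal must also cleave the less substituted ring bond of A7 without epimerising its α-centre. The difficulty is moved into the precursor and not removed.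

Key step: step 3

## Route

Step 1
Reactants: 1 isophorone (3,5,5-trimethylcyclohex-2-en-1-one)
Product: 2 (1R)-3,5,5-trimethylcyclohex-2-en-1-ol
Conditions: (S)-Me-CBS (10 mol%), BH3·SMe2, THF, −20 °C; MeOH quench
Reagents that add atoms: none
Why: Corey–Bakshi–Shibata 1,2-reduction of an enone; with the enone π-system as the large substituent the (S)-catalyst should deliver hydride to the face giving the (R)-allylic alcohol (sense to be confirmed, antipodal catalyst otherwise).

Step 2
Reactants: 2 (1R)-3,5,5-trimethylcyclohex-2-en-1-ol; 3 2-hydroxycyclohex-2-en-1-one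
Product: 4 2-{[(1S)-3,5,5-trimethylcyclohex-2-en-1-yl]oxy}cyclohex-2-en-1-one
Conditions: PPh3, DIAD, toluene, −20 °C to rt
Reagents that add atoms: none
Why: Mitsunobu etherification of the acidic diosphenol OH (pKa about 10) by SN2 displacement at the carbinol carbon with inversion, (R)-alcohol to (S)-ether; the non-polar solvent disfavours ionisation of the allylic oxyphosphonium ion.

Step 3
Reactants: 4 2-{[(1S)-3,5,5-trimethylcyclohex-2-en-1-yl]oxy}cyclohex-2-en-1-one
Product: 6 2-hydroxy-3-[(1R)-1,5,5-trimethylcyclohex-2-en-1-yl]cyclohex-2-en-1-one, via 1,2-diketone tautomer 5 (not isolated)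
Conditions: o-xylene (0.05 M), 145 °C, sealed tube, BHT (cat.), base-washed glass
Reagents that add atoms: none
Why: Concerted suprafacial [3,3] sigmatropic shift of the allyl vinyl ether (O–C2=C3 of the enone ring with C1″–C2″=C3″ of the isophoryl ring): the O–C1″ bond breaks while C3–C3″ forms through a six-membered chair-like array, and the first-formed 1,2-diketone 5 enolises to the hydrogen-bonded diosphenol 6, which makes the step irreversible. The closest known reaction type is the Claisen rearrangement of allyl ethers of diosphenols (2-allyloxycyclohex-2-enones to 3-allylcyclohexane-1,2-diones), which tolerates fully substituted allyl termini. No ring is closed; the two six-membered rings of 4 are kept and become directly C–C bonded. The only lasting new stereocentre, the quaternary carbon, is controlled by the C–O stereocentre of 4: the cyclohexene ring allows bond formation only on the face from which oxygen departs, so the (1S)-ether gives the (1R)-cyclohexenyl group, which is the (1S)-cyclohexyl group of the target after saturation (same spatial arrangement, changed CIP ranking). The transient C3–H centre of 5 is erased by enolisation. The step needs the [3,3] path to win over retro-ene loss of 3 and over ionisation to an allyl cation/diosphenolate pair, which would give [1,3] products and racemise; the non-polar medium, neutral glass and the unhindered CH terminus of the vinyl ether favour the pericyclic path, while the axial C5″ methyl syn to the forming bond raises its barrier.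

Step 4
Reactants: 6 2-hydroxy-3-[(1R)-1,5,5-trimethylcyclohex-2-en-1-yl]cyclohex-2-en-1-one
Product: 7 2-hydroxy-3-[(1S)-1,3,3-trimethylcyclohexyl]cyclohex-2-en-1-one
Conditions: H2 (1 atm), 5% Pd/C, EtOAc, rt
Reagents that add atoms: none
Why: Heterogeneous hydrogenation of the cis-disubstituted ring alkene; the tetrasubstituted, conjugated enol double bond is inert and the quaternary centre is untouched.

Step 5
Reactants: 7 2-hydroxy-3-[(1S)-1,3,3-trimethylcyclohexyl]cyclohex-2-en-1-one
Product: 8 6-oxo-2-[(1S)-1,3,3-trimethylcyclohexyl]cyclohex-1-en-1-yl trifluoromethanesulfonate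
Conditions: Tf2O, pyridine, CH2Cl2, −78 to 0 °C
Reagents that add atoms: trifluoromethanesulfonic anhydride, O=S(=O)(OS(=O)(=O)C(F)(F)F)C(F)(F)F
Why: O-sulfonylation of the existing C2 enol (the tetrasubstituted, hydrogen-bonded tautomer) gives the α-triflyloxy enone, a standard handle for cross-coupling at the enone α-carbon.

Step 6
Reactants: 9 methyl propiolate
Product: 10 methyl 2-(tributylstannyl)prop-2-enoate
Conditions: Bu3SnH, Pd(PPh3)4 (2 mol%), THF, 0 °C to rt
Reagents that add atoms: tributyltin hydride, CCCC[SnH](CCCC)CCCC
Why: Pd-catalysed syn-hydrostannation of an alkynoate, which places tin α to the ester.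

Step 7
Reactants: 8 6-oxo-2-[(1S)-1,3,3-trimethylcyclohexyl]cyclohex-1-en-1-yl trifluoromethanesulfonate; 10 methyl 2-(tributylstannyl)prop-2-enoate
Product: 11 methyl 2-[6-oxo-2-[(1S)-1,3,3-trimethylcyclohexyl]cyclohex-1-en-1-yl]prop-2-enoate
Conditions: Pd(PPh3)4 (10 mol%), CuCl (5 equiv), LiCl (6 equiv), DMSO, 60 °C
Reagents that add atoms: none
Why: Copper-accelerated Stille coupling, the variant developed for congested enol triflates and 1-substituted vinylstannanes; the electron-poor α-triflyloxy enone adds oxidatively with ease and Sn-to-Cu transmetalation carries the hindered C–C bond formation.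

Step 8
Reactants: 11 methyl 2-[6-oxo-2-[(1S)-1,3,3-trimethylcyclohexyl]cyclohex-1-en-1-yl]prop-2-enoate
Product: 12 2-[6-oxo-2-[(1S)-1,3,3-trimethylcyclohexyl]cyclohex-1-en-1-yl]prop-2-enoic acid
Conditions: LiOH·H2O, THF/MeOH/H2O, rt; then 1 M HCl
Reagents that add atoms: lithium hydroxide (hydroxide oxygen), [Li+].[OH-]
Why: Saponification of the methyl ester; no labile stereocentre is present yet and the alkene cannot migrate because C3 carries no hydrogen.

Step 9
Reactants: 12 2-[6-oxo-2-[(1S)-1,3,3-trimethylcyclohexyl]cyclohex-1-en-1-yl]prop-2-enoic acid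
Product: 13 (2R)-2-[6-oxo-2-[(1S)-1,3,3-trimethylcyclohexyl]cyclohex-1-en-1-yl]propanoic acid
Conditions: Ru(OAc)2[(R)-H8-BINAP] (1 mol%), H2 (100 atm), MeOH, 15 °C
Reagents that add atoms: none
Why: Carboxylate-directed Ru(II)–BINAP-type asymmetric hydrogenation of a 2-substituted acrylic acid (profen-type reduction) sets Cα by catalyst control, the (R)-ligand being chosen by analogy with the (S)-ligand/(S)-2-arylpropanoic acid correlation; the tetrasubstituted enone and the ketone are inert to this catalyst.

Step 10
Reactants: 13 (2R)-2-[6-oxo-2-[(1S)-1,3,3-trimethylcyclohexyl]cyclohex-1-en-1-yl]propanoic acid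
Product: 15 trimethylsilyl (2R)-2-[2-[(1S)-1,3,3-trimethylcyclohexyl]-6-(trimethylsilyloxy)cyclohexa-1,5-dien-1-yl]propanoate, via dilithium carboxylate-dienolate 14 (not isolated)
Conditions: LDA (2.2 equiv), THF, −78 °C; TMSCl (2.5 equiv), −78 to 0 °C; pentane, filtration
Reagents that add atoms: chlorotrimethylsilane, C[Si](C)(C)Cl
Why: Kinetic α′-deprotonation of the enone gives the cross-conjugated enolate and O-silylation traps it; the first equivalent of base makes the carboxylate, which protects Cα–H from deprotonation.

Step 11
Reactants: 15 trimethylsilyl (2R)-2-[2-[(1S)-1,3,3-trimethylcyclohexyl]-6-(trimethylsilyloxy)cyclohexa-1,5-dien-1-yl]propanoate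
Product: 16 (2R)-2-[(5S)-5-(hydroxymethyl)-6-oxo-2-[(1S)-1,3,3-trimethylcyclohexyl]cyclohex-1-en-1-yl]propanoic acid
Conditions: aq. HCHO (5 equiv), Sc(OTf)3 (10 mol%), chiral 6,6′-bis(1-hydroxy-2,2-dimethylpropyl)-2,2′-bipyridine (12 mol%, antipode chosen for 5S), 2,6-di-tert-butylpyridine, DME/H2O 9:1, −20 °C
Reagents that add atoms: formaldehyde, C=O
Why: Catalytic enantioselective Mukaiyama aldol (hydroxymethylation of a silicon enolate with aqueous formaldehyde under a chiral Sc(III)–bipyridine complex); the chiral Lewis acid–formaldehyde complex selects the enolate face at C6 by reagent control, the silyl ester is hydrolysed in the medium, and the cold, weakly acidic conditions avoid epimerisation and dehydration of the β-hydroxy ketone.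

Step 12
Reactants: 16 (2R)-2-[(5S)-5-(hydroxymethyl)-6-oxo-2-[(1S)-1,3,3-trimethylcyclohexyl]cyclohex-1-en-1-yl]propanoic acid
Product: 17 (2R)-2-[(5S)-5-[(formyloxy)methyl]-6-oxo-2-[(1S)-1,3,3-trimethylcyclohexyl]cyclohex-1-en-1-yl]propanoic acid (target)
Conditions: HCO2CH2CF3 (excess), THF, 50 °C
Reagents that add atoms: 2,2,2-trifluoroethyl formate, O=COCC(F)(F)F
Why: Transesterification-type O-formylation with an activated formate under neutral conditions; the primary alcohol is acylated and the carboxylic acid is not, and no base is present that could trigger E1cB loss of formate or epimerise C5 or Cα.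

## Compound list

1 | isophorone (3,5,5-trimethylcyclohex-2-en-1-one) | CC1=CC(=O)CC(C)(C)C1 | starting material
2 | (1R)-3,5,5-trimethylcyclohex-2-en-1-ol | O[C@H]1C=C(C)CC(C)(C)C1 | intermediate
3 | 2-hydroxycyclohex-2-en-1-one (enol of cyclohexane-1,2-dione) | O=C1CCCC=C1O | starting material
4 | 2-{[(1S)-3,5,5-trimethylcyclohex-2-en-1-yl]oxy}cyclohex-2-en-1-one | O=C1CCCC=C1O[C@@H]2C=C(C)CC(C)(C)C2 | intermediate
5 | 3-[(1R)-1,5,5-trimethylcyclohex-2-en-1-yl]cyclohexane-1,2-dione (C3 not defined) | O=C1CCCC([C@@]2(C)C=CCC(C)(C)C2)C1=O | intermediate (not isolated)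
6 | 2-hydroxy-3-[(1R)-1,5,5-trimethylcyclohex-2-en-1-yl]cyclohex-2-en-1-one | O=C1CCCC([C@@]2(C)C=CCC(C)(C)C2)=C1O | intermediate
7 | 2-hydroxy-3-[(1S)-1,3,3-trimethylcyclohexyl]cyclohex-2-en-1-one | O=C1CCCC([C@@]2(C)CCCC(C)(C)C2)=C1O | intermediate
8 | 6-oxo-2-[(1S)-1,3,3-trimethylcyclohexyl]cyclohex-1-en-1-yl trifluoromethanesulfonate | O=C1CCCC([C@@]2(C)CCCC(C)(C)C2)=C1OS(=O)(=O)C(F)(F)F | intermediate
9 | methyl propiolate | C#CC(=O)OC | starting material
10 | methyl 2-(tributylstannyl)prop-2-enoate | C=C(C(=O)OC)[Sn](CCCC)(CCCC)CCCC | intermediate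
11 | methyl 2-[6-oxo-2-[(1S)-1,3,3-trimethylcyclohexyl]cyclohex-1-en-1-yl]prop-2-enoate | C=C(C(=O)OC)C1=C([C@@]2(C)CCCC(C)(C)C2)CCCC1=O | intermediate
12 | 2-[6-oxo-2-[(1S)-1,3,3-trimethylcyclohexyl]cyclohex-1-en-1-yl]prop-2-enoic acid | C=C(C(=O)O)C1=C([C@@]2(C)CCCC(C)(C)C2)CCCC1=O | intermediate
13 | (2R)-2-[6-oxo-2-[(1S)-1,3,3-trimethylcyclohexyl]cyclohex-1-en-1-yl]propanoic acid | C[C@@H](C(=O)O)C1=C([C@@]2(C)CCCC(C)(C)C2)CCCC1=O | intermediate
14 | dilithium (2R)-2-[6-oxido-2-[(1S)-1,3,3-trimethylcyclohexyl]cyclohexa-1,5-dien-1-yl]propanoate | [Li+].[Li+].C[C@@H](C(=O)[O-])C1=C([C@@]2(C)CCCC(C)(C)C2)CCC=C1[O-] | intermediate (not isolated)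
15 | trimethylsilyl (2R)-2-[2-[(1S)-1,3,3-trimethylcyclohexyl]-6-(trimethylsilyloxy)cyclohexa-1,5-dien-1-yl]propanoate | C[C@@H](C(=O)O[Si](C)(C)C)C1=C([C@@]2(C)CCCC(C)(C)C2)CCC=C1O[Si](C)(C)C | intermediate
16 | (2R)-2-[(5S)-5-(hydroxymethyl)-6-oxo-2-[(1S)-1,3,3-trimethylcyclohexyl]cyclohex-1-en-1-yl]propanoic acid | C[C@@H](C(=O)O)C1=C([C@@]2(C)CCCC(C)(C)C2)CC[C@@H](CO)C1=O | intermediate
17 | (2R)-2-[(5S)-5-[(formyloxy)methyl]-6-oxo-2-[(1S)-1,3,3-trimethylcyclohexyl]cyclohex-1-en-1-yl]propanoic acid | C[C@@H](C(=O)O)C1=C([C@@]2(C)CCCC(C)(C)C2)CC[C@@H](COC=O)C1=O | target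

## Step count and least certain steps

Total steps: 12. Longest linear sequence: 11 (steps 1–5 and 7–12; step 6 is a one-step side branch).

**Step 3 (key step).**
- What may go wrong: thermal retro-ene elimination or ionisation of the allylic C–O bond may outrun the [3,3] shift. The axial 5-methyl group is syn to the forming bond, and the diosphenolate is a fair leaving group. The result would be loss of material and partial loss of chirality transfer.
- Fallback (sets out from 2, returns at 6): a different, anion-accelerated [3,3] manifold with separate ring construction. Mitsunobu esterification of 2 with commercial 6-methoxy-6-oxohexanoic acid should give, with inversion, (1S)-3,5,5-trimethylcyclohex-2-en-1-yl methyl hexanedioate F1. Ireland–Claisen rearrangement (LDA/TMSCl in excess, THF, −78 °C to reflux; only the allyl ester ketene acetal rearranges) should give 6-methoxy-6-oxo-2-[(1R)-1,5,5-trimethylcyclohex-2-en-1-yl]hexanoic acid F2. Esterification with TMSCHN2 gives dimethyl 2-[(1R)-1,5,5-trimethylcyclohex-2-en-1-yl]hexanedioate F3. Rühlmann acyloin condensation (Na, TMSCl, toluene) closes the ring to 1,2-bis(trimethylsilyloxy)-3-[(1R)-1,5,5-trimethylcyclohex-2-en-1-yl]cyclohex-1-ene F4. One equivalent of Br2 at −78 °C converts F4 into dione 5, which enolises to 6.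

**Step 2.**
- What may go wrong: ionisation of the allylic oxyphosphonium ion (tertiary allyl cation terminus) may erode the inversion or lead to elimination to the diene. C-alkylation of the ambident diosphenol is a lesser risk.
- Fallback (sets out from 1, returns at 4): build the ether without breaking the carbinol C–O bond. (R)-Me-CBS reduction of 1 gives (1S)-3,5,5-trimethylcyclohex-2-en-1-ol F5. Copper-catalysed C–O coupling (CuI, 3,4,7,8-tetramethyl-1,10-phenanthroline, Cs2CO3, toluene) of F5 with commercial 2-iodocyclohex-2-en-1-one gives 4 with retention.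

**Step 7.**
- What may go wrong: transmetalation and reductive elimination at a carbon flanked by C=O and the tert-alkyl-bearing C3 may be slow. Triflate S–O cleavage back to 7 and protodestannylation of 10 would then compete.
- Fallback (sets out from 8, returns at 11): use the smallest possible nucleophile and build the acrylate afterwards. Sonogashira coupling of 8 with trimethylsilylacetylene (Pd(PPh3)2Cl2, CuI, Et3N) gives 2-[(trimethylsilyl)ethynyl]-3-[(1S)-1,3,3-trimethylcyclohexyl]cyclohex-2-en-1-one F6. K2CO3/MeOH gives 2-ethynyl-3-[(1S)-1,3,3-trimethylcyclohexyl]cyclohex-2-en-1-one F7. Branch-selective Pd-catalysed methoxycarbonylation of the terminal alkyne (Pd(OAc)2, 2-pyridyldiphenylphosphine, MsOH, CO, MeOH) gives 11.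

**Step 11.**
- What may go wrong: protodesilylation of the silyl dienol ether by the liberated carboxylic acid would return 13. Facial selectivity may be insufficient if the Cα substituents above and below the ring plane oppose the catalyst (mismatched pairing). The product may epimerise at C5.
- Fallback (sets out from 13, returns at 16): stoichiometric aldol without catalyst control, followed by separation and recycling. Dianion 14 is treated with monomeric formaldehyde at −78 °C to give 16 together with its (5R)-epimer, (2R)-2-[(5R)-5-(hydroxymethyl)-6-oxo-2-[(1S)-1,3,3-trimethylcyclohexyl]cyclohex-1-en-1-yl]propanoic acid F9. The two are diastereomers and are separated by chromatography. F9 is re-equilibrated at C5 with a trace of mild base, or returned to 13 by retro-aldol, and recycled.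

**Step 9.**
- What may go wrong: the hindered, twisted 2-dienyl acrylic acid may bind the catalyst poorly, giving slow reduction or insufficient face selectivity.
- Fallback (sets out from 12, returns at 13): non-selective hydrogenation with an achiral cationic Rh catalyst, then separation. The product is 13 together with its Cα-epimer, (2S)-2-[6-oxo-2-[(1S)-1,3,3-trimethylcyclohexyl]cyclohex-1-en-1-yl]propanoic acid F8. These are diastereomers because of C1′ and are separated by chromatography or as (R)-1-phenylethylammonium salts. F8 is recycled by ene-diolate formation (LDA, 2 equiv) and reprotonation.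

## Further compounds

F1 | step 3 | (1S)-3,5,5-trimethylcyclohex-2-en-1-yl methyl hexanedioate | COC(=O)CCCCC(=O)O[C@@H]1C=C(C)CC(C)(C)C1
F2 | step 3 | 6-methoxy-6-oxo-2-[(1R)-1,5,5-trimethylcyclohex-2-en-1-yl]hexanoic acid (C2 not defined) | COC(=O)CCCC(C(=O)O)[C@@]1(C)C=CCC(C)(C)C1
F3 | step 3 | dimethyl 2-[(1R)-1,5,5-trimethylcyclohex-2-en-1-yl]hexanedioate (C2 not defined) | COC(=O)CCCC(C(=O)OC)[C@@]1(C)C=CCC(C)(C)C1
F4 | step 3 | 1,2-bis(trimethylsilyloxy)-3-[(1R)-1,5,5-trimethylcyclohex-2-en-1-yl]cyclohex-1-ene (C3 not defined) | C[Si](C)(C)OC1=C(O[Si](C)(C)C)C(CCC1)[C@@]2(C)C=CCC(C)(C)C2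
F5 | step 2 | (1S)-3,5,5-trimethylcyclohex-2-en-1-ol | O[C@@H]1C=C(C)CC(C)(C)C1
F6 | step 7 | 2-[(trimethylsilyl)ethynyl]-3-[(1S)-1,3,3-trimethylcyclohexyl]cyclohex-2-en-1-one | O=C1CCCC([C@@]2(C)CCCC(C)(C)C2)=C1C#C[Si](C)(C)C
F7 | step 7 | 2-ethynyl-3-[(1S)-1,3,3-trimethylcyclohexyl]cyclohex-2-en-1-one | O=C1CCCC([C@@]2(C)CCCC(C)(C)C2)=C1C#C
F8 | step 9 | (2S)-2-[6-oxo-2-[(1S)-1,3,3-trimethylcyclohexyl]cyclohex-1-en-1-yl]propanoic acid | C[C@H](C(=O)O)C1=C([C@@]2(C)CCCC(C)(C)C2)CCCC1=O
F9 | step 11 | (2R)-2-[(5R)-5-(hydroxymethyl)-6-oxo-2-[(1S)-1,3,3-trimethylcyclohexyl]cyclohex-1-en-1-yl]propanoic acid | C[C@@H](C(=O)O)C1=C([C@@]2(C)CCCC(C)(C)C2)CC[C@H](CO)C1=O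
A1 | alternative 1 | (3S)-3-(3-methoxyphenyl)-3-methylcyclohexan-1-one | COc1cccc(c1)[C@@]2(C)CCCC(=O)C2
A2 | alternative 1 | 1-methoxy-3-[(1S)-1,3,3-trimethylcyclohexyl]benzene | COc1cccc(c1)[C@@]2(C)CCCC(C)(C)C2
A3 | alternative 1 | 3-[(1S)-1,3,3-trimethylcyclohexyl]cyclohex-2-en-1-one | O=C1C=C(CCC1)[C@@]2(C)CCCC(C)(C)C2
A4 | alternative 2 | (1S)-1,3,3-trimethylcyclohexane-1-carboxylic acid | OC(=O)[C@@]1(C)CCCC(C)(C)C1
A5 | alternative 2 | tert-butyl (2R,5S)-5-{[(tert-butyldimethylsilyl)oxy]methyl}-2-methyl-4,8-dioxo-8-[(1S)-1,3,3-trimethylcyclohexyl]octanoate | C[C@H](CC(=O)[C@H](CO[Si](C)(C)C(C)(C)C)CCC(=O)[C@@]1(C)CCCC(C)(C)C1)C(=O)OC(C)(C)C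
A6 | alternative 3 | tert-butyl (2R)-2-methyl-4-[(1S)-1,3,3-trimethylcyclohexyl]but-3-ynoate | C[C@@H](C(=O)OC(C)(C)C)C#C[C@@]1(C)CCCC(C)(C)C1
A7 | alternative 3 | (2S)-2-{[(tert-butyldimethylsilyl)oxy]methyl}cyclobutan-1-one | O=C1CC[C@H]1CO[Si](C)(C)C(C)(C)C
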